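Ask of this flask how fast it runs and what holds it back, counting in fractions of the charge of X.

X 1.0 M; G 1.00 equiv; J 0.800 equiv; time 10 h

    X + G → Z + Q (k1 = 0.025 M⁻¹ min⁻¹)
    G + Q ⇌ G.Q, settled at all times (K2 = 53 M⁻¹)
    Z → E (k3 = 1.4 × 10⁻⁴ min⁻¹)
    J + Q → J.Q (k4 = 0.17 M⁻¹ min⁻¹)

- part of the X that has reacted at 10 h
- share of the unused G that is free and not bound as G.Q, at 10 h

- what is said of Q includes G.Q
- run time (flask): 10 h

1. At the charge, the clock of X with G is 40.0 min, while J catches a free Q within 7.35 min. But at the charged G, each free Q stands beside 53 bound as G.Q, so the whole stock of Q drains in about 6.62 h, slower than X reacts, and making and catching are not balanced. As a rough closure, an assumption of mine, I still set free Q where making equals catching, which leaves out what G.Q gives back.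

2. Two things slow the rate. X and G were charged equal and go one for one, so with u the unused fraction of each, their loss gives u squared. Binding as G.Q leaves a free share f of the unused G. The closure gives f times (one plus a times f) equals one, where a is the binding constant times the charge of X times the ratio of making constant to catching constant, times u squared over j, the free J in fractions of the X charge.

3. With the charged amounts a is 9.74, and the closure gives f of 27.3 %, which I use as a first guess. At u of 0.5, the Q still held in G.Q has not reached J, so j is 0.663 and a is 2.94. That gives 43.8 %, my brake, the free share of unused G at mid-run. G.Q is the resting state of G, holding more than stays free.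

4. Under u squared, the reciprocal of u climbs straight with time. Unbraked, c is 93.8 %. With the brake held, I commit to c of 86.8 % and fr of 43.8 %.

The forecast says 88 % and 38 %, because “Q builds up early and ties up much of the free G”. My c is lower and my fr higher.

The flask gives 86.3 % and 39.2 %, both within the forecast's margins. Free Q stands at 2.86 % of the X charge after 1.00 h and at 2.93 % after 10.0 h. Held on for twice the time, the brake gives 92.9 %, and the flask gives 91.7 %.

With 2.5 M of X, a runs from 24.4 to 6.88, so the brake is 31.6 % and c is 92.2 %. That flask gives c of 90.9 %, but its free share is 17.2 %.

The rate constants are assumed, and the outcome is calculated.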